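The retrosynthesis first takes the 6Z alkene back to a C6≡C7 alkyne. It then cuts the benzoate ring at C2'–C3' and C4'–C5', followed by the acyl–O bond at sn-2, the chain C5–C6 bond and the chain C1–O ether bond at sn-1.
The enabling feature is a benzene ring with the carboxyl carbon at C1' and oxygen para to it at C4'. C1', C2', C5', C6' and the carboxyl carbon match C5, C6, C3, C4 and the 5-carboxyl of a 2-pyrone; C3' and C4'–O match a ketene acetal; pyrone O1–C2 leaves as CO2.
In the forward direction, (R)-solketal is etherified with a pentynyl mesylate and the chain is grown by hydrozirconation–iodination and Sonogashira coupling to the 4E,8E-dien-6-yne. The glycerol is then unmasked, silylated at O-3 and coumaloylated at O-2.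
The benzene ring, the only ring made, arises in step 11. The alkyne is reduced to the 6Z alkene only afterwards, because an E,Z,E-triene could undergo 6π electrocyclisation at the temperature of CO2 loss; fluoride then frees O-3.
C2 of glycerol comes unchanged from (R)-solketal, and its R/S label changes along the way only through CIP priorities. The 4E alkene comes from syn hydrozirconation, 8E from (E)-hex-2-enal and 6Z from syn hydrogen delivery by activated zinc.

Key step: step 11

Remark: the target is read as 1-O-[(4E,6Z,8E)-dodeca-4,6,8-trienyl]-2-O-(4-hydroxybenzoyl)-sn-glycerol, (S) at C2. Aryl silyl ether 21 hydrolyses easily and is assumed to be carried on without chromatography.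

Step 1
Reactants: 1 pent-4-yn-1-ol
Product: 2 pent-4-yn-1-yl methanesulfonate
Conditions: MsCl, Et3N, CH2Cl2, 0 °C
Reagents that add atoms: methanesulfonyl chloride, CS(=O)(=O)Cl
Why: Mesylation of a primary alcohol is a standard sulfonylation that turns the hydroxyl group into a good leaving group for SN2 displacement and leaves the terminal alkyne untouched.

Step 2
Reactants: 3 (R)-solketal; 2 pent-4-yn-1-yl methanesulfonate
Product: 5 (4R)-2,2-dimethyl-4-[(pent-4-yn-1-yloxy)methyl]-1,3-dioxolane, via sodium alkoxide 4 (not isolated)
Conditions: NaH, THF/DMF, 0 °C; then 2, n-Bu4NI (cat.), rt → 40 °C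
Reagents that add atoms: none
Why: Williamson ether synthesis by SN2 attack of the primary alkoxide on the unhindered primary mesylate, in which the alkoxide is too weak a base to metalate the alkyne and no bond at the dioxolane stereocentre is made or broken, so that this carbon becomes C2 of a 1-O-alkyl-sn-glycerol.

Step 3
Reactants: 5 (4R)-2,2-dimethyl-4-[(pent-4-yn-1-yloxy)methyl]-1,3-dioxolane
Product: 7 (4R)-4-({[(4E)-5-iodopent-4-en-1-yl]oxy}methyl)-2,2-dimethyl-1,3-dioxolane, via alkenylzirconocene chloride 6 (not isolated)
Conditions: Cp2Zr(H)Cl (1.4 equiv), THF, rt, dark; then I2, THF, −20 °C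
Reagents that add atoms: iodine, [I][I]
Why: Hydrozirconation–iodinolysis: Zr–H adds syn to the terminal alkyne with zirconium at the less hindered terminal carbon, and iodine replaces the C–Zr bond with retention, which sets the 4E alkene while the ether and ketal oxygen functions are inert.

Step 4
Reactants: 8 (E)-hex-2-enal
Product: 9 (E)-hept-3-en-1-yne
Conditions: Me3SiCHN2, n-BuLi, THF, −78 °C; then 8, −78 °C → rt; H2O quench; product kept as a distilled stock solution (volatile)
Reagents that add atoms: (trimethylsilyl)diazomethane, C[Si](C)(C)C=[N+]=[N-]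
Why: Colvin rearrangement (one-carbon homologation of an aldehyde to a terminal alkyne): addition of the lithiated diazo compound, loss of Me3SiOLi and N2 and a 1,2-hydride shift give the alkyne under aprotic conditions, so that the conjugate addition of methanol that troubles enals under methanolic diazophosphonate conditions cannot occur and the E alkene of 8 is carried over as the future 8E alkene.

Step 5
Reactants: 7 (4R)-4-({[(4E)-5-iodopent-4-en-1-yl]oxy}methyl)-2,2-dimethyl-1,3-dioxolane; 9 (E)-hept-3-en-1-yne
Product: 10 (4R)-4-({[(4E,8E)-dodeca-4,8-dien-6-yn-1-yl]oxy}methyl)-2,2-dimethyl-1,3-dioxolane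
Conditions: PdCl2(PPh3)2 (3 mol %), CuI (6 mol %), Et3N, THF, rt, degassed
Reagents that add atoms: none
Why: Sonogashira coupling: oxidative addition of the alkenyl iodide to zerovalent palladium, transfer of the copper acetylide and reductive elimination all proceed with retention at room temperature, so the C5–C6 bond forms with both E alkenes intact.

Step 6
Reactants: 10 (4R)-4-({[(4E,8E)-dodeca-4,8-dien-6-yn-1-yl]oxy}methyl)-2,2-dimethyl-1,3-dioxolane
Product: 11 (2S)-3-[(4E,8E)-dodeca-4,8-dien-6-yn-1-yloxy]propane-1,2-diol
Conditions: AcOH/H2O (4:1), 40 °C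
Reagents that add atoms: none
Why: Acid-catalysed ketal hydrolysis cleaves only the C–O bonds of the acetone-derived carbon, so that the configuration at C2 is kept, and the dienyne and the ether tolerate dilute acetic acid.

Step 7
Reactants: 11 (2S)-3-[(4E,8E)-dodeca-4,8-dien-6-yn-1-yloxy]propane-1,2-diol
Product: 12 (2R)-1-[(tert-butyldimethylsilyl)oxy]-3-[(4E,8E)-dodeca-4,8-dien-6-yn-1-yloxy]propan-2-ol
Conditions: TBSCl (1.05 equiv), imidazole, CH2Cl2, −10 °C → 0 °C
Reagents that add atoms: tert-butyldimethylsilyl chloride, CC(C)(C)[Si](C)(C)Cl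
Why: Sterically controlled monosilylation of a 1,2-diol: the bulky silyl chloride reacts much faster at the primary O-3 than at the secondary O-2 when used in near-stoichiometric amount at low temperature, and the tert-butyldimethylsilyl ether is chosen because it must later survive aqueous methanol in step 12.

Step 8
Reactants: 13 coumalic acid
Product: 14 coumaloyl chloride (2-oxo-2H-pyran-5-carbonyl chloride)
Conditions: SOCl2, reflux; excess removed in vacuo, recrystallisation
Reagents that add atoms: thionyl chloride, O=S(Cl)Cl
Why: Conversion of a carboxylic acid into its chloride with thionyl chloride, which the acid-stable 2-pyrone ring tolerates, gives a crystalline acyl donor free of any nucleophilic activator.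

Step 9
Reactants: 12 (2R)-1-[(tert-butyldimethylsilyl)oxy]-3-[(4E,8E)-dodeca-4,8-dien-6-yn-1-yloxy]propan-2-ol; 14 coumaloyl chloride
Product: 15 (2R)-1-[(tert-butyldimethylsilyl)oxy]-3-[(4E,8E)-dodeca-4,8-dien-6-yn-1-yloxy]propan-2-yl 2-oxo-2H-pyran-5-carboxylate
Conditions: 14 (1.4 equiv), 2,6-lutidine (2 equiv), CH2Cl2, −20 °C → rt
Reagents that add atoms: none
Why: Acylation of a secondary alcohol with an acid chloride, in which the hindered pyridine base only scavenges HCl (protecting the silyl ether) and, unlike unhindered amines, cannot add to the electrophilic C6 of the pyrone; the C2–O bond is untouched, so configuration is retained.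

Step 10
Reactants: 16 trimethylsilyl acetate
Product: 18 1,1-bis(trimethylsilyloxy)ethene, via lithium enolate 17 (not isolated)
Conditions: LiN(i-Pr)2, THF, −78 °C; Me3SiCl, −78 °C → rt; pentane, filtration, fractional distillation
Reagents that add atoms: chlorotrimethylsilane, C[Si](C)(C)Cl
Why: Ketene silyl acetal formation by kinetic enolisation of the silyl ester and trapping of the lithium enolate on oxygen by the hard silyl chloride; the minor C-silylated isomer is removed by the distillation.

Step 11
Reactants: 15 (2R)-1-[(tert-butyldimethylsilyl)oxy]-3-[(4E,8E)-dodeca-4,8-dien-6-yn-1-yloxy]propan-2-yl 2-oxo-2H-pyran-5-carboxylate; 18 1,1-bis(trimethylsilyloxy)ethene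
Product: 21 (2R)-1-[(tert-butyldimethylsilyl)oxy]-3-[(4E,8E)-dodeca-4,8-dien-6-yn-1-yloxy]propan-2-yl 4-(trimethylsilyloxy)benzoate, via bridged lactone 19 (not isolated), via cyclohexadiene 20 (not isolated)
Conditions: 18 (3 equiv), toluene, 60 °C → 100 °C, Ar, dark; volatiles removed in vacuo
Reagents that add atoms: none
Why: The electron-rich CH2 terminus of 18 attacks C6 of the pyrone (β to the 5-ester and vinylogously conjugated to the lactone carbonyl) while its acetal carbon closes onto C3, in a concerted but strongly asynchronous inverse-electron-demand Diels–Alder reaction that gives the 2-oxabicyclo[2.2.2]octenone 19. Lactone 19 expels CO2 by retro-[4+2] to give diene 20, and 1,2-elimination of Me3SiOH across CH2–C(OSiMe3)2 aromatises 20 to 21. The reaction type is the known conversion of coumalate esters with ketene acetals and enol ethers into 4-oxygenated benzoates by cycloaddition, decarboxylation and elimination, here run with a bis-silyl acetal of comparable nucleophilicity so that the ring oxygen appears as a labile silyl ether. The six-membered carbocycle is closed intermolecularly by [4+2] cycloaddition (bonds C6–CH2 and C3–C(O)2, which become C2'–C3' and C4'–C5'), and no stereocentre is created in 21, because the two uncontrolled bridgehead centres of 19 are erased on aromatisation and glycerol C2 is remote and untouched. Para rather than meta regiochemistry follows from the matched polarisation of the two partners, and chemoselectivity follows from the much higher HOMO of the acetal, used in excess, compared with the neutral dienyne chain, which does not add to the pyrone at 100 °C and cannot electrocyclise while its central unit is a linear alkyne. Excess 18 also resilylates any phenol set free by silanol or moisture, so the material should converge on 21.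

Step 12
Reactants: 21 (2R)-1-[(tert-butyldimethylsilyl)oxy]-3-[(4E,8E)-dodeca-4,8-dien-6-yn-1-yloxy]propan-2-yl 4-(trimethylsilyloxy)benzoate
Product: 22 (2R)-1-[(tert-butyldimethylsilyl)oxy]-3-[(4E,6Z,8E)-dodeca-4,6,8-trien-1-yloxy]propan-2-yl 4-hydroxybenzoate
Conditions: Zn dust activated with Cu(OAc)2 and AgNO3, MeOH/H2O/1,4-dioxane, rt → 35 °C, Ar, dark; filtration, pH 7 buffer
Reagents that add atoms: none
Why: Boland reduction: the activated zinc surface delivers two hydrogens from the protic medium to the same face of the conjugated alkyne, which gives the 6Z alkene and stops there, leaving the 4E and 8E alkenes, the ester and the alkyl silyl ether untouched, while the aqueous methanol solvolyses the labile aryl trimethylsilyl ether.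

Step 13
Reactants: 22 (2R)-1-[(tert-butyldimethylsilyl)oxy]-3-[(4E,6Z,8E)-dodeca-4,6,8-trien-1-yloxy]propan-2-yl 4-hydroxybenzoate
Product: 23 (2S)-1-[(4E,6Z,8E)-dodeca-4,6,8-trien-1-yloxy]-3-hydroxypropan-2-yl 4-hydroxybenzoate (target)
Conditions: HF·pyridine, pyridine, THF, 0 °C, dark; Me3SiOMe quench; rapid chromatography on boric-acid-treated silica
Reagents that add atoms: none
Why: Fluoride-induced cleavage of the primary silyl ether in a weakly acidic, pyridine-buffered medium at low temperature, conditions under which the base-catalysed shift of the acyl group from O-2 to O-3 and isomerisation of the triene are both slow; the stereocentre is not involved.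

Compound list
1 | pent-4-yn-1-ol | C#CCCCO | starting material
2 | pent-4-yn-1-yl methanesulfonate | C#CCCCOS(C)(=O)=O | intermediate
3 | (R)-solketal, [(4R)-2,2-dimethyl-1,3-dioxolan-4-yl]methanol | OC[C@H](CO1)OC1(C)C | starting material
4 | sodium alkoxide of 3 | [Na+].[O-]C[C@H](CO1)OC1(C)C | intermediate
5 | (4R)-2,2-dimethyl-4-[(pent-4-yn-1-yloxy)methyl]-1,3-dioxolane | C#CCCCOC[C@H](CO1)OC1(C)C | intermediate
6 | chlorobis(cyclopentadienyl)[(1E)-5-{[(4R)-2,2-dimethyl-1,3-dioxolan-4-yl]methoxy}pent-1-en-1-yl]zirconium | Cl[Zr](C1C=CC=C1)(C1C=CC=C1)/C=C/CCCOC[C@H](CO1)OC1(C)C | intermediate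
7 | (4R)-4-({[(4E)-5-iodopent-4-en-1-yl]oxy}methyl)-2,2-dimethyl-1,3-dioxolane | I/C=C/CCCOC[C@H](CO1)OC1(C)C | intermediate
8 | (E)-hex-2-enal | CCC/C=C/C=O | starting material
9 | (E)-hept-3-en-1-yne | CCC/C=C/C#C | intermediate
10 | (4R)-4-({[(4E,8E)-dodeca-4,8-dien-6-yn-1-yl]oxy}methyl)-2,2-dimethyl-1,3-dioxolane | CCC/C=C/C#C/C=C/CCCOC[C@H](CO1)OC1(C)C | intermediate
11 | (2S)-3-[(4E,8E)-dodeca-4,8-dien-6-yn-1-yloxy]propane-1,2-diol (1-O-dienynyl-sn-glycerol) | CCC/C=C/C#C/C=C/CCCOC[C@H](CO)O | intermediate
12 | (2R)-1-[(tert-butyldimethylsilyl)oxy]-3-[(4E,8E)-dodeca-4,8-dien-6-yn-1-yloxy]propan-2-ol | CCC/C=C/C#C/C=C/CCCOC[C@H](CO[Si](C)(C)C(C)(C)C)O | intermediate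
13 | coumalic acid (2-oxo-2H-pyran-5-carboxylic acid) | OC(=O)C1=COC(=O)C=C1 | starting material
14 | coumaloyl chloride (2-oxo-2H-pyran-5-carbonyl chloride) | ClC(=O)C1=COC(=O)C=C1 | intermediate
15 | (2R)-1-[(tert-butyldimethylsilyl)oxy]-3-[(4E,8E)-dodeca-4,8-dien-6-yn-1-yloxy]propan-2-yl 2-oxo-2H-pyran-5-carboxylate | CCC/C=C/C#C/C=C/CCCOC[C@H](CO[Si](C)(C)C(C)(C)C)OC(=O)C1=COC(=O)C=C1 | intermediate
16 | trimethylsilyl acetate | CC(=O)O[Si](C)(C)C | starting material
17 | lithium 1-(trimethylsilyloxy)ethenolate | [Li+].C=C([O-])O[Si](C)(C)C | intermediate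
18 | 1,1-bis(trimethylsilyloxy)ethene (ketene bis(trimethylsilyl) acetal) | C=C(O[Si](C)(C)C)O[Si](C)(C)C | intermediate
19 | 8,8-bis(trimethylsilyloxy)-3-oxo-2-oxabicyclo[2.2.2]oct-5-ene-6-carboxylate of alcohol 12 (mixture at the two transient bridgeheads) | CCC/C=C/C#C/C=C/CCCOC[C@H](CO[Si](C)(C)C(C)(C)C)OC(=O)C1=CC2C(=O)OC1CC2(O[Si](C)(C)C)O[Si](C)(C)C | intermediate
20 | 4,4-bis(trimethylsilyloxy)cyclohexa-1,5-diene-1-carboxylate of alcohol 12 | CCC/C=C/C#C/C=C/CCCOC[C@H](CO[Si](C)(C)C(C)(C)C)OC(=O)C1=CCC(O[Si](C)(C)C)(O[Si](C)(C)C)C=C1 | intermediate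
21 | (2R)-1-[(tert-butyldimethylsilyl)oxy]-3-[(4E,8E)-dodeca-4,8-dien-6-yn-1-yloxy]propan-2-yl 4-(trimethylsilyloxy)benzoate | CCC/C=C/C#C/C=C/CCCOC[C@H](CO[Si](C)(C)C(C)(C)C)OC(=O)c1ccc(O[Si](C)(C)C)cc1 | intermediate
22 | (2R)-1-[(tert-butyldimethylsilyl)oxy]-3-[(4E,6Z,8E)-dodeca-4,6,8-trien-1-yloxy]propan-2-yl 4-hydroxybenzoate | CCC/C=C/C=C\C=C\CCCOC[C@H](CO[Si](C)(C)C(C)(C)C)OC(=O)c1ccc(O)cc1 | intermediate
23 | (2S)-1-[(4E,6Z,8E)-dodeca-4,6,8-trien-1-yloxy]-3-hydroxypropan-2-yl 4-hydroxybenzoate | CCC/C=C/C=C\C=C\CCCOC[C@H](CO)OC(=O)c1ccc(O)cc1 | target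

Total step count: 13.
Longest linear sequence: 10 steps (1, 2, 3, 5, 6, 7, 9, 11, 12, 13).

Steps most likely to fail

Risk at step 11. The addition may stop after the C6–CH2 bond has formed, with silyl transfer to the dienolate and opening of the lactone in place of closure at C3. Adventitious moisture may also consume the acetal before it adds. The fallback sets out from 12 and comes back at 21. The arene is taken from commercial 4-hydroxybenzoic acid instead of being built. Hexamethyldisilazane converts the acid into trimethylsilyl 4-(trimethylsilyloxy)benzoate F1, and SOCl2 turns the silyl ester of F1 into 4-(trimethylsilyloxy)benzoyl chloride F2. This chloride acylates 12 (pyridine, CH2Cl2, 0 °C) to give 21. Steps 8 to 10 then fall away and steps 12 and 13 follow unchanged.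

Risk at step 9. Acylation of the hindered secondary hydroxyl may be slow without a nucleophilic catalyst. The pyrone may open or oligomerise through addition of base or chloride at C6. HCl may strip the silyl ether, followed by acylation at O-3. The fallback sets out from 12 and comes back at 15, and it uses no amine. Alcohol 12 is heated with Bu3SnOMe in toluene, with azeotropic removal of methanol, to give the tributylstannyl ether of 12 F3. Its Sn–O bond is acylated directly by 14 in CH2Cl2 at 0 °C to give 15 under neutral conditions, and the tin halide is removed over KF on silica.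

Risk at step 12. Conversion of the lipophilic late intermediate in the aqueous medium may be incomplete, the triene may be over-reduced, the alkene geometry may erode, and the primary silyl ether may slowly solvolyse with a subsequent acyl shift. The fallback sets out from 21 and comes back at 22. The Z geometry then comes from a stoichiometric syn hydrometalation and stereoretentive protonolysis in an anhydrous medium instead of a heterogeneous reduction. Dicyclohexylborane (THF, 0 °C) adds to the alkyne faster than to the disubstituted alkenes and gives the 6-(dicyclohexylboryl)triene F4; the 7-boryl regioisomer converges on the same product. Acetic acid at rt replaces boron by hydrogen with retention to give the aryl trimethylsilyl ether of 22 F5. Brief stirring in aqueous methanol at pH 7 removes the aryl silyl group and gives 22.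

Further compounds
F1 | step 11 | trimethylsilyl 4-(trimethylsilyloxy)benzoate | C[Si](C)(C)OC(=O)c1ccc(O[Si](C)(C)C)cc1
F2 | step 11 | 4-(trimethylsilyloxy)benzoyl chloride | ClC(=O)c1ccc(O[Si](C)(C)C)cc1
F3 | step 9 | tributylstannyl ether of 12 | CCC/C=C/C#C/C=C/CCCOC[C@H](CO[Si](C)(C)C(C)(C)C)O[Sn](CCCC)(CCCC)CCCC
F4 | step 12 | (2R)-1-[(tert-butyldimethylsilyl)oxy]-3-{[(4E,8E)-6-(dicyclohexylboryl)dodeca-4,6,8-trien-1-yl]oxy}propan-2-yl 4-(trimethylsilyloxy)benzoate, C5 and C8 cis on C6=C7 | CCC/C=C/C=C(B(C1CCCCC1)C1CCCCC1)\C=C\CCCOC[C@H](CO[Si](C)(C)C(C)(C)C)OC(=O)c1ccc(O[Si](C)(C)C)cc1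
F5 | step 12 | (2R)-1-[(tert-butyldimethylsilyl)oxy]-3-[(4E,6Z,8E)-dodeca-4,6,8-trien-1-yloxy]propan-2-yl 4-(trimethylsilyloxy)benzoate | CCC/C=C/C=C\C=C\CCCOC[C@H](CO[Si](C)(C)C(C)(C)C)OC(=O)c1ccc(O[Si](C)(C)C)cc1
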